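Compound numbers are those of the steps and the compound list below; "farnesyl" always means (2E,6E)-3,7,11-trimethyldodeca-2,6,10-trien-1-yl, attached through C1'.

## The problem

The target 14 is a 2,2-disubstituted benzofuran-3(2H)-one: a resorcinol-derived ring A fused to a five-membered ring B (O1, C2, C3, C3a, C7a) that carries the C3 ketone, with a phenol at C6 and, on C2, a hydroxyl group and an all-E farnesyl chain. C2 is the only stereocentre, (R), and no other element of the molecule can relay chirality to it, so it must be set by a reagent or a catalyst. C2 is also a hemiketal carbon: its alkoxide can open to an achiral 1,2-diketone phenoxide and reclose, so the centre has to be made late and must not be left in basic medium. The chain holds three trisubstituted olefins, two of defined E geometry, which will not tolerate strong protic or Lewis acids, electrophilic epoxidants, osmium-based dihydroxylation or hydrogenation. Every oxidation therefore has to be aimed at an enol or enolate and not at a C=C bond. The C6 phenol sits para to the ketone, is acidic, and needs a mask that withstands hydride and hydroxide bases yet leaves under neutral conditions. The feature that opens the route is that O1–C2–C3 of ring B coincides with O1, C3 and C4 of a 4-hydroxycoumarin once a carbonyl carbon is inserted between O1 and C2. C3 of a 4-hydroxycoumarin is the nucleophilic carbon of a cyclic 1,3-dicarbonyl, so the chain and a leaving group can both be placed there chemoselectively before that carbonyl carbon is excised.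

## Retrosynthesis

**14 ⇒ 13 (benzylic C–O bond on O6).** The phenol is traced to its 4-methoxybenzyl ether 13.
- A silyl ether would not survive the ethoxide of coumarin formation or the hydroxide of the ring contraction.
- An allyl ether would be ionised in the palladium step.
- A methyl or benzyl ether would need a Lewis acid or hydrogenation, neither of which the chain allows.
- 13 is no simpler in skeleton, but it has no acidic phenol.
- The forward reaction must be neutral, which a quinone oxidant in buffered wet dichloromethane provides.

**13 ⇒ 11 (C2–OH bond).** Removing the hydroxyl oxygen gives the C2–H ketone 11, which reacts as its enolate 12.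
- Oxygen and a phase-transfer catalyst would hold the hemiketal in aqueous base, where ring-chain equilibration is expected.
- Dihydroxylation or epoxidation of an enol derivative could not distinguish C2=C3 from the three chain olefins.
- A chiral N-sulfonyloxaziridine reacts only with the enolate at −78 °C, and its conjugate base is quenched cold.
- The cut removes the only stereocentre, since 11 is enolisable and effectively achiral.
- The forward reaction has to deliver one oxygen atom to the Si face of C2 and be quenched before the alkoxide opens.

**11 ⇒ 8 (O1–C2 bond, with a carbonyl carbon put back between O1 and C2).** Ring B of 11 becomes the lactone ring of the 3-chlorochromane-2,4-dione 8: C2 of 11 is the chlorinated C3 of 8 and C3 of 11 is its C4.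
- Direct C2-farnesylation of a ring B ketone would suffer from O- versus C-alkylation and double alkylation.
- Halogenating an open-chain 2-hydroxyaryl ketone would compete with the chain olefins.
- In the coumarin series both substituents go onto a 1,3-dicarbonyl carbon, where selective C-functionalisation is routine.
- 8 is one carbon larger, but it comes from commodity materials.
- The forward reaction is a lactone opening to 9, an O1–C2 closure to 10 and a decarboxylation.

**8 ⇒ 7 (C3–Cl bond).** The chlorine is removed to give the 3-farnesyl-4-hydroxycoumarin 7.
- Chlorine is chosen over bromine because the 3-bromo dione is a stronger positive-halogen donor and is more prone to elimination.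
- The forward reaction only has to prefer the enol carbon over the chain olefins.

**7 ⇒ 5 + 6 (C3–C1' bond).** The whole C15 chain is detached as farnesyl bromide 6, leaving the coumarin 5.
- O-alkylation followed by sigmatropic shift would attach the chain through its tertiary carbon, so that route is excluded.
- This is the largest simplification in the plan: 6 is purchased with both E olefins in place.
- The forward reaction has to be C-selective, linear-selective and geometry-retentive, which palladium pi-allyl chemistry offers.

**5 ⇒ 2 + 3 (C2–C3 and O1–C2 bonds of the lactone).** The lactone carbonyl is traced to diethyl carbonate 3 and the ring to the acetophenone 2, by way of the beta-keto ester 4.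
- This is the standard assembly of 4-hydroxycoumarins.
- It asks only that the O4 protecting group resist hydride and ethoxide at 110 °C.

**2 ⇒ 1 (O4–benzyl bond).** The ether is cut back to 2,4-dihydroxyacetophenone 1. The chelated 2-OH is much less reactive than the 4-OH, so no second protecting group is needed.

## Roads not taken

**Alternative 1:** The cut goes through a spiro-oxirane spanning C2 and C1'. The C2 hydroxyl is traced to the oxirane A2, and A2 to the (Z)-farnesylidene benzofuranone A1, with the phenol as a triisopropylsilyl ether. In the forward sense an alkyl hydroperoxide and hydroxide, under a cinchona-derived quaternary ammonium salt, would epoxidise the electron-poor C2=C1' bond of A1 (Weitz–Scheffer epoxidation) and set C2.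
- Merits: the reaction is catalytic and well studied on chalcone-type enones, and A1 should be short to make by aldol condensation. The oxidant is a nucleophile, so the electron-rich chain olefins are left alone.
- Where it is better: the C2 oxygen stays locked in the oxirane until the ring is opened, whereas the chosen plan passes through the free hemiketal alkoxide for a short time in step 6.
- Weak points: A1 is a dienone, so the hydroperoxide may add at C3' instead of C1'. A2 must then be opened reductively at C1'–O only. Electron-transfer reductants cleave the bond alpha to the ketone (C2–O), which destroys the centre. Palladium-hydride opening of the vinyl oxirane can deliver hydride to C3' and move the 2',3' olefin. The aryl silyl ether is also exposed to hydroxide.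
- Comparison: the length is about the same. Against its own weaker point the chosen plan sets the fact that C1' is never oxidised, so no C–O bond has to be removed again and the olefin positions are never in question.

**Alternative 2:** The cut is the C2–C3 bond. Ring B is opened to the aryl ester A3, a salicylaldehyde whose phenol oxygen carries the homofarnesoyl group. A chiral aminoindanol-derived triazolylidene would convert the aldehyde into an acyl-anion equivalent that adds to the ester carbonyl, giving the silyl-protected hemiketal A4 with ring B and C2 formed together.
- Merits: this is the shortest road. Ring, C–C bond, stereocentre and the correct oxidation level at C2 arrive in one catalytic step, with no separate oxidation, no halogen and no carbon discarded. In step count and atom economy it is clearly better than the chosen plan.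
- Weak points: the acceptor is an unactivated ester, for which acyl-anion addition is not established. The adduct is the hemiketal alkoxide itself, a tetrahedral intermediate of acyl transfer, which under the basic carbene conditions should expel the aryloxide and reclose without control. Plain acyl transfer from the aryl ester to carbene or base competes.
- Comparison: the chosen plan is three to four steps longer. It offers a direct precedent for each bond formation and sets C2 at −78 °C under stoichiometric reagent control with an immediate acid quench.

**Alternative 3:** The cut removes two bonds of ring A, C3a–C7a and C4–C5. The benzene ring is traced to the 2-pyrone A5, which carries an alpha-farnesyl ynone on its C3 oxygen. On heating, the alkyne would add across C3 and C6 of the pyrone (intramolecular Diels–Alder reaction), closing ring B with the first bond, and decarboxylative aromatisation would give the benzofuranone A6.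
- Merits: the key step is neutral and needs no reagent. The oxygenation pattern of ring A is fixed by the pyrone and cannot go astray, and no base-sensitive halo dione is involved. In these respects it equals or betters the chosen plan.
- Weak points: ring A is a resorcinol that can be bought, so the cascade builds what needs no building. A5 needs a 3,5-dioxygenated pyrone, an etherification at a hindered carbon alpha to a ketone and a sensitive terminal ynone, which is more work than the whole chosen route. Long heating of an ynone beside a 1,5-diene chain invites ene-type side reactions. A6 is only the silyl analogue of 11, so C2 is still unset and the same hydroxylation would follow.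
- Comparison: the chosen plan reaches 11 in five steps from commodity chemicals.

Key step: step 5

Remarks on the chemistry:
- C2 of 13 and 14 is a hemiketal carbon and is assumed to keep its configuration as the neutral hemiketal in non-basic media, so everything after C2–O formation is run cold and buffered.
- The oxaziridine antipode drawn in step 6, derived from (1S)-10-camphorsulfonic acid, is assumed to be the one that oxidises the Si face of C2; if the sense proves opposite, its mirror image is used with no other change.

## Route

Step 1
Reactants: 1 2,4-dihydroxyacetophenone
Product: 2 1-[2-hydroxy-4-(4-methoxybenzyloxy)phenyl]ethan-1-one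
Conditions: 4-methoxybenzyl chloride, K2CO3, NaI (cat.), acetone, reflux
Reagents that add atoms: 4-methoxybenzyl chloride, COc1ccc(CCl)cc1
Why: Williamson etherification; the 4-OH is free and the more acidic, whereas the 2-OH is held in a hydrogen bond to the acetyl carbonyl, so one equivalent of base and halide should alkylate O4 only.

Step 2
Reactants: 2 1-[2-hydroxy-4-(4-methoxybenzyloxy)phenyl]ethan-1-one; 3 diethyl carbonate
Product: 5 4-hydroxy-7-(4-methoxybenzyloxy)-2H-chromen-2-one, via beta-keto ester 4 (not isolated)
Conditions: NaH, toluene, 110 °C; then 1 M HCl, 0 °C
Reagents that add atoms: none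
Why: Claisen-type C-acylation of the ketone enolate by the carbonate gives the beta-keto ester 4, whose phenoxide lactonises with loss of ethoxide; the product leaves the equilibria as its stabilised sodium enolate and is freed by cold acid, which the aryl benzyl ether tolerates. This is the standard route from 2-hydroxyacetophenones to 4-hydroxycoumarins.

Step 3
Reactants: 5 4-hydroxy-7-(4-methoxybenzyloxy)-2H-chromen-2-one; 6 (2E,6E)-farnesyl bromide
Product: 7 4-hydroxy-7-(4-methoxybenzyloxy)-3-[(2E,6E)-farnesyl]-2H-chromen-2-one
Conditions: 5 (1.2 equiv), Et3N (1.2 equiv), Pd(PPh3)4 (5 mol %), THF, 0 °C to rt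
Reagents that add atoms: none
Why: Tsuji–Trost allylation; zerovalent palladium ionises 6 to the farnesyl pi-allyl complex and the soft C3 carbon of the coumarin anion attacks its unsubstituted terminus, which should give the linear product with the 2',3'-E geometry retained. Any 4-O-farnesyl ether from background alkylation is an allyl ester of a vinylogous acid and is re-ionised by the catalyst, so material should funnel to C-alkylated 7; the small excess of 5 limits a second farnesylation.

Step 4
Reactants: 7 4-hydroxy-7-(4-methoxybenzyloxy)-3-[(2E,6E)-farnesyl]-2H-chromen-2-one
Product: 8 rac-3-chloro-7-(4-methoxybenzyloxy)-3-[(2E,6E)-farnesyl]chromane-2,4-dione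
Conditions: N-chlorosuccinimide, CH2Cl2, 0 °C, dark
Reagents that add atoms: N-chlorosuccinimide, O=C1CCC(=O)N1Cl
Why: Electrophilic alpha-chlorination of a cyclic 1,3-dicarbonyl enol; C3 is far more nucleophilic than the isolated trisubstituted olefins, which the N-chloroimide should not touch at 0 °C without an acid or selenium catalyst. The quaternary centre forms as a racemate, which does not matter because step 5 destroys it.

Step 5
Reactants: 8 rac-3-chloro-7-(4-methoxybenzyloxy)-3-[(2E,6E)-farnesyl]chromane-2,4-dione
Product: 11 rac-6-(4-methoxybenzyloxy)-2-[(2E,6E)-farnesyl]-1-benzofuran-3(2H)-one, via ring-opened alpha-chloro keto acid 9 (not isolated), via benzofuranone-2-carboxylic acid 10 (not isolated)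
Conditions: LiOH (3 equiv), degassed THF/H2O, 0 °C to rt, argon, slow addition of 8 to the base; then aq. citric acid to pH 4, rt to 40 °C
Reagents that add atoms: none
Why: The lactone carbonyl of 8 is an aryl ester next to the chlorinated carbon and is the most electrophilic site, so hydroxide should attack there and open the ring irreversibly to the phenoxide carboxylate 9. The phenoxide of 9, fixed ortho to the ketone, then attacks the former C3 and expels chloride in a 5-exo-tet substitution that both neighbouring carbonyls accelerate; this forms O1–C2 and closes ring B as the keto acid 10. Mild acidification turns 10 into a free beta-keto acid, which loses the former lactone carbon as CO2 and gives 11; if 9 loses CO2 before it cyclises, the resulting alpha-chloro ketone closes by the same 5-exo-tet displacement, so both orders converge on 11. The closest known reaction type is the Perkin-type base-induced contraction of 3-halocoumarins to benzofurans, used here at the 3-halo-3-alkylchromane-2,4-dione oxidation level, which leads to 2-alkylbenzofuran-3(2H)-ones. No controlled stereocentre arises, since C2 of 11 is enolisable and racemic and is fixed only in step 6. The step needs substitution at the chlorinated carbon to outrun loss of HCl towards C1' and needs hydroxide to prefer the lactone over the C4 ketone; the entropic advantage of a five-membered closure by a neighbouring phenoxide and the higher electrophilicity of the aryl ester should secure both. Adding 8 slowly to excess cold base under argon keeps 8 away from the enolate of 11 (chlorine transfer) and keeps oxygen away from that enolate.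

Step 6
Reactants: 11 rac-6-(4-methoxybenzyloxy)-2-[(2E,6E)-farnesyl]-1-benzofuran-3(2H)-one
Product: 13 (2R)-2-hydroxy-6-(4-methoxybenzyloxy)-2-[(2E,6E)-farnesyl]-1-benzofuran-3(2H)-one, via sodium enolate 12 (not isolated)
Conditions: NaN(SiMe3)2, THF, −78 °C; [(8,8-dichlorocamphoryl)sulfonyl]oxaziridine, −78 °C; AcOH in THF, −78 °C
Reagents that add atoms: [(8,8-dichlorocamphoryl)sulfonyl]oxaziridine from (1S)-10-camphorsulfonic acid, CC1(C)[C@@H]2CC[C@]13CS(=O)(=O)N4O[C@@]34C2(Cl)Cl
Why: Enolate hydroxylation with a chiral N-sulfonyloxaziridine, the reaction established for 2-alkyl-1-indanone and 2-alkyl-1-tetralone enolates; the enolate carbon attacks the oxaziridine oxygen in an SN2-type transfer, and the chain olefins do not react at this temperature. The stereocentre is set by reagent control: the camphor-derived reagent has to deliver oxygen to the Si face of C2 (the face on which O1, C3 and C1' run anticlockwise), which gives (R). Acetic acid at −78 °C should protonate the hemiketal alkoxide before it can open to the diketone phenoxide.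

Step 7
Reactants: 13 (2R)-2-hydroxy-6-(4-methoxybenzyloxy)-2-[(2E,6E)-farnesyl]-1-benzofuran-3(2H)-one
Product: 14 (2R)-2,6-dihydroxy-2-[(2E,6E)-3,7,11-trimethyldodeca-2,6,10-trien-1-yl]-1-benzofuran-3(2H)-one
Conditions: DDQ, CH2Cl2/pH 7 phosphate buffer, 0 °C
Reagents that add atoms: none
Why: Oxidative cleavage of a 4-methoxybenzyl ether; hydride abstraction from the anisyl CH2 gives an oxocarbenium ion that water hydrolyses to the phenol and the aldehyde. The medium stays neutral, so the hemiketal is not deprotonated and C2 should keep its configuration; C2 is quaternary and cannot be dehydrogenated, and isolated trisubstituted olefins are inert to the quinone at 0 °C.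

## Compound list

1 | 2,4-dihydroxyacetophenone | CC(=O)c1ccc(O)cc1O | starting material
2 | 1-[2-hydroxy-4-(4-methoxybenzyloxy)phenyl]ethan-1-one | CC(=O)c1ccc(OCc2ccc(OC)cc2)cc1O | intermediate
3 | diethyl carbonate | CCOC(=O)OCC | starting material
4 | ethyl 3-[2-hydroxy-4-(4-methoxybenzyloxy)phenyl]-3-oxopropanoate (sodium salt in the flask, not isolated) | CCOC(=O)CC(=O)c1ccc(OCc2ccc(OC)cc2)cc1O | intermediate
5 | 4-hydroxy-7-(4-methoxybenzyloxy)-2H-chromen-2-one | O=c1cc(O)c2ccc(OCc3ccc(OC)cc3)cc2o1 | intermediate
6 | (2E,6E)-farnesyl bromide, (2E,6E)-1-bromo-3,7,11-trimethyldodeca-2,6,10-triene | CC(C)=CCC/C(C)=C/CC/C(C)=C/CBr | starting material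
7 | 4-hydroxy-7-(4-methoxybenzyloxy)-3-[(2E,6E)-farnesyl]-2H-chromen-2-one | CC(C)=CCC/C(C)=C/CC/C(C)=C/Cc1c(O)c2ccc(OCc3ccc(OC)cc3)cc2oc1=O | intermediate
8 | rac-3-chloro-7-(4-methoxybenzyloxy)-3-[(2E,6E)-farnesyl]chromane-2,4-dione | CC(C)=CCC/C(C)=C/CC/C(C)=C/CC1(Cl)C(=O)Oc2cc(OCc3ccc(OC)cc3)ccc2C1=O | intermediate
9 | rac-(4E,8E)-2-chloro-2-[2-hydroxy-4-(4-methoxybenzyloxy)benzoyl]-5,9,13-trimethyltetradeca-4,8,12-trienoic acid (dilithium salt in the flask, not isolated) | CC(C)=CCC/C(C)=C/CC/C(C)=C/CC(Cl)(C(=O)O)C(=O)c1ccc(OCc2ccc(OC)cc2)cc1O | intermediate
10 | rac-6-(4-methoxybenzyloxy)-3-oxo-2-[(2E,6E)-farnesyl]-2,3-dihydro-1-benzofuran-2-carboxylic acid (lithium salt in the flask, not isolated) | CC(C)=CCC/C(C)=C/CC/C(C)=C/CC1(C(=O)O)Oc2cc(OCc3ccc(OC)cc3)ccc2C1=O | intermediate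
11 | rac-6-(4-methoxybenzyloxy)-2-[(2E,6E)-farnesyl]-1-benzofuran-3(2H)-one | CC(C)=CCC/C(C)=C/CC/C(C)=C/CC1Oc2cc(OCc3ccc(OC)cc3)ccc2C1=O | intermediate
12 | sodium 6-(4-methoxybenzyloxy)-2-[(2E,6E)-farnesyl]-1-benzofuran-3-olate (not isolated) | CC(C)=CCC/C(C)=C/CC/C(C)=C/Cc1oc2cc(OCc3ccc(OC)cc3)ccc2c1[O-].[Na+] | intermediate
13 | (2R)-2-hydroxy-6-(4-methoxybenzyloxy)-2-[(2E,6E)-farnesyl]-1-benzofuran-3(2H)-one | CC(C)=CCC/C(C)=C/CC/C(C)=C/C[C@@]1(O)Oc2cc(OCc3ccc(OC)cc3)ccc2C1=O | intermediate
14 | (2R)-2,6-dihydroxy-2-[(2E,6E)-3,7,11-trimethyldodeca-2,6,10-trien-1-yl]-1-benzofuran-3(2H)-one | CC(C)=CCC/C(C)=C/CC/C(C)=C/C[C@@]1(O)Oc2cc(O)ccc2C1=O | target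

## Step count and risks

Total step count: 7. Longest linear sequence: 7 steps, from 1 to 14.

**Step 5 (key step).**
- What may go wrong: in aqueous base the product exists as its enolate beside unreacted 8, which is a positive-chlorine donor. Chlorine transfer between the two, air oxidation of the enolate and loss of HCl towards C1' can each divert material.
- Fallback: from 8, NaOMe in MeOH/THF at −20 °C opens the lactone by methanolysis and the same 5-exo-tet closure gives methyl 6-(4-methoxybenzyloxy)-3-oxo-2-[(2E,6E)-farnesyl]-2,3-dihydro-1-benzofuran-2-carboxylate F1. F1 is quaternary at C2 and can neither enolise nor accept chlorine. Krapcho dealkoxycarbonylation (LiCl, wet DMSO, 130 °C, argon) then removes the ester carbon under neutral conditions and returns to 11.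

**Step 6.**
- What may go wrong: ring opening of the hemiketal alkoxide to the diketone phenoxide and unselective reclosure before the quench would erode the configuration. Facial discrimination by the reagent on this oxygen-containing enolate may also be insufficient.
- Fallback: from 11, hydroxylation with the achiral 3-phenyl-2-(phenylsulfonyl)oxaziridine under the same conditions gives the racemic hemiketal rac-2-hydroxy-6-(4-methoxybenzyloxy)-2-[(2E,6E)-farnesyl]-1-benzofuran-3(2H)-one F2. F2 is resolved by preparative chromatography on a polysaccharide chiral stationary phase with a neutral eluent, which returns to 13. The unwanted enantiomer is racemised on purpose with a trace of amine base, through the same ring-chain equilibrium, and recycled.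

**Step 3.**
- What may go wrong: alkylation at O4 may not be fully corrected by the catalyst, a second farnesylation at C3 can occur, and the 2',3' olefin can isomerise through the pi-allyl complex.
- Fallback: from 2, the dianion (LiN(iPr)2, 2.2 equiv, THF, −78 °C) is alkylated at the methyl carbon with 6 to give (4E,8E)-1-[2-hydroxy-4-(4-methoxybenzyloxy)phenyl]-5,9,13-trimethyltetradeca-4,8,12-trien-1-one F3. F3 is cyclised with 3 and NaH as in step 2 and gives 7 directly, so that no ambident coumarin anion and no pi-allyl intermediate are involved.

**Step 7.**
- What may go wrong: cleavage of the electron-poor aryl benzyl ether may be slow, which would prolong contact of the hemiketal with the acidic hydroquinone and water (erosion of configuration) and allow allylic oxidation.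
- Fallback: the deprotection is moved ahead of the stereocentre. From 8, DDQ in CH2Cl2/pH 7 buffer gives rac-3-chloro-7-hydroxy-3-[(2E,6E)-farnesyl]chromane-2,4-dione F4, which has neither an enol nor a hemiketal. The LiOH contraction of step 5 with one more equivalent of base gives rac-6-hydroxy-2-[(2E,6E)-farnesyl]-1-benzofuran-3(2H)-one F5. Hydroxylation of the dianion of F5 (NaN(SiMe3)2, 2.2 equiv, then the oxaziridine of step 6, AcOH at −78 °C) gives 14, so the stereocentre is made in the last operation.

## Further compounds

F1 | step 5 | methyl rac-6-(4-methoxybenzyloxy)-3-oxo-2-[(2E,6E)-farnesyl]-2,3-dihydro-1-benzofuran-2-carboxylate | CC(C)=CCC/C(C)=C/CC/C(C)=C/CC1(C(=O)OC)Oc2cc(OCc3ccc(OC)cc3)ccc2C1=O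
F2 | step 6 | rac-2-hydroxy-6-(4-methoxybenzyloxy)-2-[(2E,6E)-farnesyl]-1-benzofuran-3(2H)-one | CC(C)=CCC/C(C)=C/CC/C(C)=C/CC1(O)Oc2cc(OCc3ccc(OC)cc3)ccc2C1=O
F3 | step 3 | (4E,8E)-1-[2-hydroxy-4-(4-methoxybenzyloxy)phenyl]-5,9,13-trimethyltetradeca-4,8,12-trien-1-one | CC(C)=CCC/C(C)=C/CC/C(C)=C/CCC(=O)c1ccc(OCc2ccc(OC)cc2)cc1O
F4 | step 7 | rac-3-chloro-7-hydroxy-3-[(2E,6E)-farnesyl]chromane-2,4-dione | CC(C)=CCC/C(C)=C/CC/C(C)=C/CC1(Cl)C(=O)Oc2cc(O)ccc2C1=O
F5 | step 7 | rac-6-hydroxy-2-[(2E,6E)-farnesyl]-1-benzofuran-3(2H)-one | CC(C)=CCC/C(C)=C/CC/C(C)=C/CC1Oc2cc(O)ccc2C1=O
A1 | alternative 1 | (Z)-2-[(2E,6E)-3,7,11-trimethyldodeca-2,6,10-trien-1-ylidene]-6-(triisopropylsilyloxy)-1-benzofuran-3(2H)-one | CC(C)=CCC/C(C)=C/CC/C(C)=C/C=C1\Oc2cc(O[Si](C(C)C)(C(C)C)C(C)C)ccc2C1=O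
A2 | alternative 1 | spiro-oxirane of the C2=C1' bond of A1, C2 configured as in the target, 6-triisopropylsilyl ether | CC(C)=CCC/C(C)=C/CC/C(C)=C/[C@@H]3[C@@]1(O3)Oc2cc(O[Si](C(C)C)(C(C)C)C(C)C)ccc2C1=O
A3 | alternative 2 | 2-formyl-5-(triisopropylsilyloxy)phenyl (3E,7E)-4,8,12-trimethyltrideca-3,7,11-trienoate | CC(C)=CCC/C(C)=C/CC/C(C)=C/CC(=O)Oc1cc(O[Si](C(C)C)(C(C)C)C(C)C)ccc1C=O
A4 | alternative 2 | (2R)-2-hydroxy-2-[(2E,6E)-farnesyl]-6-(triisopropylsilyloxy)-1-benzofuran-3(2H)-one | CC(C)=CCC/C(C)=C/CC/C(C)=C/C[C@@]1(O)Oc2cc(O[Si](C(C)C)(C(C)C)C(C)C)ccc2C1=O
A5 | alternative 3 | rac-3-{[(6E,10E)-7,11,15-trimethyl-3-oxohexadeca-6,10,14-trien-1-yn-4-yl]oxy}-5-(triisopropylsilyloxy)-2H-pyran-2-one | CC(C)=CCC/C(C)=C/CC/C(C)=C/CC(Oc1cc(O[Si](C(C)C)(C(C)C)C(C)C)coc1=O)C(=O)C#C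
A6 | alternative 3 | rac-2-[(2E,6E)-farnesyl]-6-(triisopropylsilyloxy)-1-benzofuran-3(2H)-one | CC(C)=CCC/C(C)=C/CC/C(C)=C/CC1Oc2cc(O[Si](C(C)C)(C(C)C)C(C)C)ccc2C1=O
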